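**Plan**
- Retrosynthesis: the O8 side-chain ester is cut first, then the C8–O and C9–O bonds (back to a Z ring olefin), then the C8=C9 bond of the ten-membered ring (two vinyl groups). The seco compound is cut further at C1=C10 (olefination), at both oxiranes, at C3–C4 (sp2–sp2 coupling), at C4=C5 (Wittig) and at C7–C8 (conjugate addition).
- Forward: the γ-lactone ring comes first (chiral-pool butenolide, vinyl addition, α-methylenation). The chain C5→C1 is then grown on it, epoxidised twice and capped with a 2-vinyl acrylate. The ten-membered carbocycle is closed last by C8=C9 metathesis, and the C8/C9 oxygens and the two acyl groups follow.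
- Enabling feature: C8 and C9 are neighbouring ring CH–O carbons with cis oxygens (the retron of a Z ring olefin), lying between C7 of the lactone ring and C10 of the enoate. The open chain between them is pre-folded by four cis or ring-fused two-atom units: the C1=C10 enoate (C2 cis to C9), the cis C2–C3 and C4–C5 oxiranes, and the trans-fused lactone on C6–C7.
- Stereochemistry: C6 from (S)-5-(hydroxymethyl)furan-2(5H)-one; C7 by anti conjugate addition; C2/C3 by Sharpless epoxidation (reagent control); C4/C5 by substrate-controlled epoxidation (allylic 1,3-strain); C8/C9 relayed from C7 by an iodonium/acetoxonium double inversion; the side-chain oxirane by a second Sharpless epoxidation.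

Key step: step 13

Numbering: target (germacrane) numbering is used for all intermediates. C1–C10 are the ring carbons, C11/C12/C13 the lactone α-carbon, carbonyl and exocyclic CH2, C14 the ester carbon on C10, C15 the methyl on C4. The α face is the face of H-7. Target: 2R,3R,4R,5R,6S,7R,8S,9R; side chain 2S,3S.

Assumption: electrophiles should add to the Z C8=C9 bond of the ring-closed diene on the exposed α face (ring bond C7–C6 perpendicular to the olefin, H-7 eclipsed, as in 3-substituted Z-cycloalkenes of medium size). Osmylation would then give the 8α,9α-diol, so the 8β,9β oxygens are delivered by the double inversion of step 14.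

Step 1
Reactants: 1 (S)-5-(hydroxymethyl)furan-2(5H)-one
Product: 2 (S)-5-[(tert-butyldimethylsilyloxy)methyl]furan-2(5H)-one
Conditions: TBSCl, imidazole, DMF, 0 °C to rt
Reagents that add atoms: tert-butyldimethylsilyl chloride, CC(C)(C)[Si](C)(C)Cl
Why: Standard silyl ether formation masks the primary alcohol for the organometallic steps; the C6 stereocentre is not involved.

Step 2
Reactants: 2 (S)-5-[(tert-butyldimethylsilyloxy)methyl]furan-2(5H)-one
Product: 3 (4R,5S)-5-[(tert-butyldimethylsilyloxy)methyl]-4-vinyldihydrofuran-2(3H)-one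
Conditions: CH2=CHMgBr, CuBr·SMe2 (cat.), THF, −78 °C; aq NH4Cl
Reagents that add atoms: vinylmagnesium bromide, C=C[Mg]Br
Why: Copper-catalysed conjugate addition of the vinyl Grignard reagent to the butenolide takes place anti to the C5 silyloxymethyl group and so sets C7 trans to C6 (substrate control).

Step 3
Reactants: 3 (4R,5S)-5-[(tert-butyldimethylsilyloxy)methyl]-4-vinyldihydrofuran-2(3H)-one
Product: 6 (4S,5S)-5-[(tert-butyldimethylsilyloxy)methyl]-3-methylene-4-vinyldihydrofuran-2(3H)-one, via Mannich base 4 (not isolated), via ammonium iodide 5 (not isolated)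
Conditions: LiN(i-Pr)2, THF, −78 °C; CH2=NMe2+ I−, −78 to 0 °C; MeI, MeOH, rt; aq NaHCO3, CH2Cl2
Reagents that add atoms: N,N-dimethylmethyleneiminium iodide (Eschenmoser's salt), C=[N+](C)C.[I-]; iodomethane, CI (to intermediate 5 only)
Why: Mannich reaction of the lactone lithium enolate with Eschenmoser's salt, N-methylation and Hofmann-type elimination install the exocyclic methylene; C6 and C7 are untouched and the transient C11 centre disappears.

Step 4
Reactants: 6 (4S,5S)-5-[(tert-butyldimethylsilyloxy)methyl]-3-methylene-4-vinyldihydrofuran-2(3H)-one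
Product: 7 (4S,5S)-5-(hydroxymethyl)-3-methylene-4-vinyldihydrofuran-2(3H)-one
Conditions: HF·pyridine, THF, 0 °C to rt
Reagents that add atoms: none
Why: Acidic fluoride cleaves the silyl ether (desilylation) without adding to the Michael-acceptor lactone.

Step 5
Reactants: 7 (4S,5S)-5-(hydroxymethyl)-3-methylene-4-vinyldihydrofuran-2(3H)-one
Product: 8 (2S,3S)-4-methylene-5-oxo-3-vinyltetrahydrofuran-2-carbaldehyde
Conditions: Dess–Martin periodinane, CH2Cl2, 0 °C to rt; used crude
Reagents that add atoms: none
Why: Dess–Martin oxidation gives the α-acyloxy aldehyde under neutral conditions, so C6 should not epimerise.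

Step 6
Reactants: 8 (2S,3S)-4-methylene-5-oxo-3-vinyltetrahydrofuran-2-carbaldehyde
Product: 9 (4S,5S)-5-[(Z)-2-iodoprop-1-en-1-yl]-3-methylene-4-vinyldihydrofuran-2(3H)-one
Conditions: EtPPh3I, n-BuLi, THF, rt; I2, −78 °C; NaN(SiMe3)2, −78 °C; then 8, −78 to −20 °C
Reagents that add atoms: ethyltriphenylphosphonium iodide, CC[P+](c1ccccc1)(c1ccccc1)c1ccccc1.[I-]; iodine, II
Why: Stork–Zhao-type Wittig olefination with the α-iodo ylide Ph3P=C(I)CH3 is Z-selective (kinetic cis-oxaphosphetane of a non-stabilised ylide), which places iodine cis to C6 as needed for the cis C3/C6 pair at C4=C5.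

Step 7
Reactants: 9 (4S,5S)-5-[(Z)-2-iodoprop-1-en-1-yl]-3-methylene-4-vinyldihydrofuran-2(3H)-one; 10 (Z)-3-(tributylstannyl)prop-2-en-1-ol
Product: 11 (4S,5R)-5-[(1Z,3Z)-5-hydroxy-2-methylpenta-1,3-dien-1-yl]-3-methylene-4-vinyldihydrofuran-2(3H)-one
Conditions: Cu(O2CC4H3S) (copper thiophene-2-carboxylate), NMP, 0 °C to rt
Reagents that add atoms: none
Why: Copper-mediated Stille-type coupling forms the C3–C4 bond with retention of both olefin geometries and avoids zerovalent palladium, which could ionise the allylic C6–O lactone bond.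

Step 8
Reactants: 11 (4S,5R)-5-[(1Z,3Z)-5-hydroxy-2-methylpenta-1,3-dien-1-yl]-3-methylene-4-vinyldihydrofuran-2(3H)-one
Product: 12 (4S,5R)-5-{(Z)-2-[(2S,3R)-3-(hydroxymethyl)oxiran-2-yl]prop-1-en-1-yl}-3-methylene-4-vinyldihydrofuran-2(3H)-one (target numbering 2R,3S,6R,7S)
Conditions: Ti(OiPr)4 (cat.), D-(−)-diethyl tartrate (cat.), t-BuOOH, 4 Å molecular sieves, CH2Cl2, −20 °C
Reagents that add atoms: tert-butyl hydroperoxide, CC(C)(C)OO
Why: Sharpless asymmetric epoxidation of the Z-allylic alcohol is chemoselective for C2=C3 and, with the D-tartrate, should deliver oxygen to the face that gives the (2R,3S)-epoxy alcohol (reagent control sets C2 and C3).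

Step 9
Reactants: 12 (the cis-2,3-epoxy alcohol)
Product: 13 (4S,5S)-5-{(2R,3R)-3-[(2R,3R)-3-(hydroxymethyl)oxiran-2-yl]-3-methyloxiran-2-yl}-3-methylene-4-vinyldihydrofuran-2(3H)-one (target numbering 2R,3R,4R,5R,6S,7S)
Conditions: dimethyldioxirane, acetone, 0 °C
Reagents that add atoms: dimethyldioxirane, CC1(C)OO1
Why: The dioxirane epoxidises the only electron-rich (trisubstituted) olefin; because H-3 and H-6 eclipse the Z-olefin (allylic 1,3-strain), C2 and C7 shield one face and oxygen should add from the face of the two allylic oxygens, which sets C4 and C5 anti to the 2,3-oxirane and threo to O6 (substrate control, both allylic centres matched).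

Step 10
Reactants: 13 (the bis-oxirane alcohol)
Product: 14 bis-oxirane aldehyde (C1 = CHO; target numbering 2S,3R,4R,5R,6S,7S)
Conditions: Dess–Martin periodinane, pyridine, CH2Cl2, 0 °C; used at once
Reagents that add atoms: none
Why: Buffered Dess–Martin oxidation of the primary alcohol gives the cis-epoxy aldehyde without opening either oxirane or epimerising C2.

Step 11
Reactants: 15 trimethyl phosphonoacetate; 16 acetaldehyde
Product: 17 methyl 2-(dimethoxyphosphoryl)but-2-enoate (E/Z mixture)
Conditions: piperidine (cat.), AcOH (cat.), 4 Å molecular sieves, toluene, 60 °C, sealed vessel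
Reagents that add atoms: none
Why: Knoevenagel condensation of the phosphonoacetate with acetaldehyde; the E/Z mixture is acceptable because both isomers give the same allyl anion in step 12.

Step 12
Reactants: 14 bis-oxirane aldehyde; 17 methyl 2-(dimethoxyphosphoryl)but-2-enoate
Product: 18 seco ester: methyl (E)-2-vinyl-3-[bis-oxirane lactone]acrylate (C2 cis to the vinyl group across C1=C10; target numbering 2R,3R,4R,5R,6S,7S)
Conditions: 17, LiN(i-Pr)2, THF, −78 °C; then 14, −78 to 0 °C; product used directly
Reagents that add atoms: none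
Why: γ-Deprotonation gives a phosphonate- and ester-stabilised allyl anion that attacks the aldehyde through its α-carbon and eliminates dimethyl phosphate (Horner–Wadsworth–Emmons olefination of an α-substituted phosphonoacetate), which should give mainly the enoate with C2 trans to CO2Me and cis to the vinyl group, the geometry of the target C1=C10 bond.

Step 13
Reactants: 18 seco ester
Product: 19 methyl 2α,3α:4β,5β-diepoxygermacra-1(10),8Z,11(13)-trien-12,6α-olid-14-oate (C2 cis to C9 across C1=C10; 2R,3R,4R,5R,6S,7S)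
Conditions: second-generation Hoveyda–Grubbs catalyst (cat.), 1,4-benzoquinone (cat.), toluene, high dilution, 80 °C, argon sparge
Reagents that add atoms: none
Why: Ring-closing olefin metathesis: the ruthenium alkylidene forms at the C7 vinyl group, adds [2+2] to the terminal CH=CH2 of the 2-vinyl acrylate to give a ruthenacyclobutane, and cycloreversion releases ethene and closes the ring through the C8=C9 bond. The closest known reaction type is ring-closing metathesis to ten-membered germacranolide carbocycles that carry a spectator α-methylene lactone, and to cyclic 1,3-dienes from a terminal diene. One ring is closed, the ten-membered carbocycle, by head-to-head metathesis of two terminal vinyl groups; no ring of the substrate is opened. No stereocentre is created; the new C8=C9 olefin can only be Z because the ring already holds three cis two-atom units (C1=C10 and the C2–C3 and C4–C5 oxiranes), and this Z olefin is the retron of the cis C8/C9 dioxygenation. The step needs chemoselectivity among five olefins and cyclisation in preference to oligomerisation: the trisubstituted enoate C1=C10 and the 1,1-disubstituted methylene lactone are electron-poor, hindered spectators, no other disubstituted olefin is left because C2–C3 and C4–C5 are already oxiranes, and the four cis or ring-fused units fold the chain so that C8 and C9 face each other, with high dilution and removal of ethene doing the rest.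

Step 14
Reactants: 19 ring-closed triene
Product: 21 methyl 9β-acetoxy-8β-hydroxy-2α,3α:4β,5β-diepoxygermacra-1(10),11(13)-dien-12,6α-olid-14-oate (2R,3R,4R,5R,6S,7R,8S,9R), via iodoacetate 20 (not isolated)
Conditions: I2, AgOAc, AcOH, rt, dark; then H2O (wet AcOH), 45 °C; NaHCO3 work-up
Reagents that add atoms: silver acetate, CC(=O)[O-].[Ag+]; water, O; iodine, II (to intermediate 20 only)
Why: Woodward cis-hydroxylation: the iodonium ion should form on the exposed α face of the Z C8=C9 bond, acetate opens it at the allylic C9 from the β face, silver-assisted displacement of the C8 iodide by the neighbouring acetate gives the β-face 1,3-dioxolan-2-ylium ion, and water then gives the cis 8β,9β-hydroxy acetate with the acetyl group expected to stay on the less hindered, less basic allylic O9 (both new stereocentres are set from C7 by double inversion).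

Step 15
Reactants: 22 methyl angelate (methyl (Z)-2-methylbut-2-enoate)
Product: 23 (Z)-2-methylbut-2-en-1-ol
Conditions: i-Bu2AlH, CH2Cl2, −78 to 0 °C; Rochelle salt work-up
Reagents that add atoms: none
Why: i-Bu2AlH reduces the ester to the allylic alcohol (1,2-reduction) with retention of the Z geometry.

Step 16
Reactants: 23 (Z)-2-methylbut-2-en-1-ol
Product: 24 [(2R,3S)-2,3-dimethyloxiran-2-yl]methanol
Conditions: Ti(OiPr)4 (cat.), D-(−)-diethyl tartrate (cat.), t-BuOOH, 4 Å molecular sieves, CH2Cl2, −20 °C
Reagents that add atoms: tert-butyl hydroperoxide, CC(C)(C)OO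
Why: Sharpless asymmetric epoxidation of the trisubstituted Z-allylic alcohol with the D-tartrate should give the (2R,3S)-epoxy alcohol, syn addition keeping the two methyl groups trans (reagent control sets both side-chain centres).

Step 17
Reactants: 24 [(2R,3S)-2,3-dimethyloxiran-2-yl]methanol
Product: 25 (2S,3S)-2,3-dimethyloxirane-2-carboxylic acid
Conditions: RuCl3·xH2O (cat.), NaIO4, CCl4/MeCN/H2O, rt
Reagents that add atoms: sodium periodate, [Na+].[O-]I(=O)(=O)=O
Why: Ruthenium tetroxide generated in situ oxidises the primary alcohol to the glycidic acid without touching the oxirane or its stereocentres (the descriptor at C2 changes only through priorities).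

Step 18
Reactants: 21 hydroxy acetate; 25 (2S,3S)-2,3-dimethyloxirane-2-carboxylic acid
Product: 27 CNP0077535.3 (target), via mixed anhydride 26 (not isolated)
Conditions: 25, 2,4,6-trichlorobenzoyl chloride, Et3N, toluene, rt; then 21, DMAP, 0 °C to rt
Reagents that add atoms: 2,4,6-trichlorobenzoyl chloride, O=C(Cl)c1c(Cl)cc(Cl)cc1Cl (to intermediate 26 only)
Why: Yamaguchi esterification through the mixed anhydride acylates the remaining C8 hydroxyl with retention at every stereocentre; low temperature and DMAP catalysis are meant to outrun 1,2-acetyl migration from O9.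

**Compound list**
1 | (S)-5-(hydroxymethyl)furan-2(5H)-one | O=C1O[C@H](CO)C=C1 | starting material
2 | (S)-5-[(tert-butyldimethylsilyloxy)methyl]furan-2(5H)-one | O=C1O[C@H](CO[Si](C)(C)C(C)(C)C)C=C1 | intermediate
3 | (4R,5S)-5-[(tert-butyldimethylsilyloxy)methyl]-4-vinyldihydrofuran-2(3H)-one | C1C(=O)O[C@H](CO[Si](C)(C)C(C)(C)C)[C@H]1C=C | intermediate
4 | Mannich base: (4S,5S)-5-[(tert-butyldimethylsilyloxy)methyl]-3-[(dimethylamino)methyl]-4-vinyldihydrofuran-2(3H)-one (C3 epimers) | CN(C)CC1C(=O)O[C@H](CO[Si](C)(C)C(C)(C)C)[C@H]1C=C | intermediate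
5 | trimethylammonium iodide of 4 | C[N+](C)(C)CC1C(=O)O[C@H](CO[Si](C)(C)C(C)(C)C)[C@H]1C=C.[I-] | intermediate
6 | (4S,5S)-5-[(tert-butyldimethylsilyloxy)methyl]-3-methylene-4-vinyldihydrofuran-2(3H)-one | C=C1C(=O)O[C@H](CO[Si](C)(C)C(C)(C)C)[C@H]1C=C | intermediate
7 | (4S,5S)-5-(hydroxymethyl)-3-methylene-4-vinyldihydrofuran-2(3H)-one | C=C1C(=O)O[C@H](CO)[C@H]1C=C | intermediate
8 | (2S,3S)-4-methylene-5-oxo-3-vinyltetrahydrofuran-2-carbaldehyde | C=C1C(=O)O[C@H](C=O)[C@H]1C=C | intermediate
9 | (4S,5S)-5-[(Z)-2-iodoprop-1-en-1-yl]-3-methylene-4-vinyldihydrofuran-2(3H)-one | C=C1C(=O)O[C@H](/C=C(C)\I)[C@H]1C=C | intermediate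
10 | (Z)-3-(tributylstannyl)prop-2-en-1-ol | OC/C=C\[Sn](CCCC)(CCCC)CCCC | starting material
11 | (4S,5R)-5-[(1Z,3Z)-5-hydroxy-2-methylpenta-1,3-dien-1-yl]-3-methylene-4-vinyldihydrofuran-2(3H)-one | C=C1C(=O)O[C@H](/C=C(C)\C=C/CO)[C@H]1C=C | intermediate
12 | (4S,5R)-5-{(Z)-2-[(2S,3R)-3-(hydroxymethyl)oxiran-2-yl]prop-1-en-1-yl}-3-methylene-4-vinyldihydrofuran-2(3H)-one | C=C1C(=O)O[C@H](/C=C(C)\[C@@H]2O[C@@H]2CO)[C@H]1C=C | intermediate
13 | (4S,5S)-5-{(2R,3R)-3-[(2R,3R)-3-(hydroxymethyl)oxiran-2-yl]-3-methyloxiran-2-yl}-3-methylene-4-vinyldihydrofuran-2(3H)-one | C=C1C(=O)O[C@H]([C@H]2O[C@@]2(C)[C@@H]3O[C@@H]3CO)[C@H]1C=C | intermediate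
14 | bis-oxirane aldehyde (13 with C1 = CHO; target numbering 2S,3R,4R,5R,6S,7S) | C=C1C(=O)O[C@H]([C@H]2O[C@@]2(C)[C@@H]3O[C@@H]3C=O)[C@H]1C=C | intermediate
15 | trimethyl phosphonoacetate | COC(=O)CP(=O)(OC)OC | starting material
16 | acetaldehyde | CC=O | starting material
17 | methyl 2-(dimethoxyphosphoryl)but-2-enoate (E/Z) | CC=C(C(=O)OC)P(=O)(OC)OC | intermediate
18 | seco ester: methyl (E)-2-vinyl-3-[bis-oxirane lactone]acrylate (C2 cis to vinyl; 2R,3R,4R,5R,6S,7S) | C=C1C(=O)O[C@H]([C@H]2O[C@@]2(C)[C@@H]3O[C@@H]3/C=C(\C=C)C(=O)OC)[C@H]1C=C | intermediate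
19 | methyl 2α,3α:4β,5β-diepoxygermacra-1(10),8Z,11(13)-trien-12,6α-olid-14-oate (2R,3R,4R,5R,6S,7S) | C=C1C(=O)O[C@H]2[C@H]1/C=C\C(C(=O)OC)=C/[C@H]1O[C@H]1[C@]1(C)O[C@H]21 | intermediate
20 | 9β-acetoxy-8α-iodo derivative of 19 (7S,8R,9R) | C=C1C(=O)O[C@H]2[C@H]1[C@@H](I)[C@H](OC(C)=O)/C(C(=O)OC)=C\[C@H]1O[C@H]1[C@]1(C)O[C@H]21 | intermediate
21 | methyl 9β-acetoxy-8β-hydroxy-2α,3α:4β,5β-diepoxygermacra-1(10),11(13)-dien-12,6α-olid-14-oate (2R,3R,4R,5R,6S,7R,8S,9R) | C=C1C(=O)O[C@H]2[C@H]1[C@H](O)[C@H](OC(C)=O)/C(C(=O)OC)=C\[C@H]1O[C@H]1[C@]1(C)O[C@H]21 | intermediate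
22 | methyl angelate, methyl (Z)-2-methylbut-2-enoate | C/C=C(/C)C(=O)OC | starting material
23 | (Z)-2-methylbut-2-en-1-ol | C/C=C(/C)CO | intermediate
24 | [(2R,3S)-2,3-dimethyloxiran-2-yl]methanol | OC[C@@]1(C)O[C@H]1C | intermediate
25 | (2S,3S)-2,3-dimethyloxirane-2-carboxylic acid | OC(=O)[C@@]1(C)O[C@H]1C | intermediate
26 | (2S,3S)-2,3-dimethyloxirane-2-carboxylic 2,4,6-trichlorobenzoic anhydride | O=C(OC(=O)c1c(Cl)cc(Cl)cc1Cl)[C@@]1(C)O[C@H]1C | intermediate
27 | CNP0077535.3: methyl 9β-acetoxy-8β-[(2S,3S)-2,3-dimethyloxirane-2-carbonyloxy]-2α,3α:4β,5β-diepoxygermacra-1(10),11(13)-dien-12,6α-olid-14-oate (2R,3R,4R,5R,6S,7R,8S,9R) | C=C1C(=O)O[C@H]2[C@H]1[C@H](OC(=O)[C@@]1(C)O[C@H]1C)[C@H](OC(C)=O)/C(C(=O)OC)=C\[C@H]1O[C@H]1[C@]1(C)O[C@H]21 | target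

**Step count and risks**

Total: 18 steps. Longest linear sequence: 14 steps (steps 1–10, 12, 13, 14, 18).

Step 13 (ring-closing metathesis). What may go wrong: intermolecular metathesis (oligomerisation) may win, the catalyst may be arrested by chelation of the vinyl carbene to the C14 ester, or the chain stiffened by two oxiranes may fail to close. Fallback: the ring is closed before the second oxirane is made, on a more flexible chain. It sets out from 12. Buffered Dess–Martin oxidation would give the epoxy aldehyde F1. Olefination with the anion of 17, as in step 12, would give the triene ester F2. Metathesis under the conditions of step 13 would give the macrocyclic 4Z-olefin F3; the trisubstituted C4=C5 bond is inert to the catalyst. Dimethyldioxirane should then epoxidise the only electron-rich trisubstituted olefin of F3 from the β face, anti to C2 and C7. The route is rejoined at 19.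

Step 14 (Woodward cis-hydroxylation). What may go wrong: acid- or silver-induced opening of an oxirane, transannular participation of an oxirane oxygen or the lactone carbonyl in the iodonium opening, or scrambling of the acetyl group between O8 and O9. Fallback: osmylation followed by two separate inversions. It sets out from 19. OsO4 with N-methylmorpholine N-oxide should give, from the same exposed α face, the 8α,9α-diol F4. 1,1'-Sulfonyldiimidazole and DBU would give the cyclic sulfate F5. CsOAc in DMF should open it at the allylic C9 with inversion to the sulfate monoester F6. Catalytic H2SO4 in wet THF would hydrolyse this to the 9β-acetoxy-8α-alcohol F7. Mitsunobu esterification (PPh3, diisopropyl azodicarboxylate) with acid 25 inverts C8. The route is rejoined at target 27, bypassing 21 and step 18.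

Step 12 (olefination with the ambident phosphonate anion). What may go wrong: attack through the γ-carbon, poor control of the C1=C10 geometry, or base-induced epimerisation of the cis-epoxy aldehyde. Fallback: a two-stage aldol-type route. It sets out from 14. Indium powder and methyl (E)-4-bromobut-2-enoate in THF/H2O (Barbier-type vinylogous Reformatsky reaction, bond formation at the carbon α to the ester) should give the α-vinyl β-hydroxy ester F8 as a diastereomer mixture. MsCl and Et3N give the mesylate F9, and DBU-induced E1cB elimination gives the enoate. The route is rejoined at 18.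

Further compounds
F1 | step 13 | epoxy aldehyde from 12 (C1 = CHO, C4=C5 olefin kept; target numbering 2S,3S,6R,7S) | C=C1C(=O)O[C@H](/C=C(C)\[C@@H]2O[C@@H]2C=O)[C@H]1C=C
F2 | step 13 | triene ester: 18 with a Z C4=C5 olefin in place of the 4,5-oxirane | C=C1C(=O)O[C@H](/C=C(C)\[C@@H]2O[C@@H]2/C=C(\C=C)C(=O)OC)[C@H]1C=C
F3 | step 13 | methyl 2α,3α-epoxygermacra-1(10),4Z,8Z,11(13)-tetraen-12,6α-olid-14-oate (2R,3S,6R,7S) | C/C1=C/[C@H]2OC(=O)C(=C)[C@@H]2/C=C\C(C(=O)OC)=C/[C@H]2O[C@@H]12
F4 | step 14 | 8α,9α-diol of 19 (7R,8R,9S) | C=C1C(=O)O[C@H]2[C@H]1[C@@H](O)[C@@H](O)/C(C(=O)OC)=C\[C@H]1O[C@H]1[C@]1(C)O[C@H]21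
F5 | step 14 | 8α,9α-cyclic sulfate of F4 | C=C1C(=O)O[C@H]2[C@H]1[C@H]3OS(=O)(=O)O[C@H]3/C(C(=O)OC)=C\[C@H]1O[C@H]1[C@]1(C)O[C@H]21
F6 | step 14 | caesium 9β-acetoxy-8α-sulfate (not isolated) | C=C1C(=O)O[C@H]2[C@H]1[C@@H](OS(=O)(=O)[O-])[C@H](OC(C)=O)/C(C(=O)OC)=C\[C@H]1O[C@H]1[C@]1(C)O[C@H]21.[Cs+]
F7 | step 14 | 9β-acetoxy-8α-alcohol (C8 epimer of 21; 7R,8R,9R) | C=C1C(=O)O[C@H]2[C@H]1[C@@H](O)[C@H](OC(C)=O)/C(C(=O)OC)=C\[C@H]1O[C@H]1[C@]1(C)O[C@H]21
F8 | step 12 | α-vinyl β-hydroxy ester from 14 (C1/C10 epimers) | C=C1C(=O)O[C@H]([C@H]2O[C@@]2(C)[C@@H]3O[C@@H]3C(O)C(C=C)C(=O)OC)[C@H]1C=C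
F9 | step 12 | mesylate of F8 (not isolated) | C=C1C(=O)O[C@H]([C@H]2O[C@@]2(C)[C@@H]3O[C@@H]3C(OS(C)(=O)=O)C(C=C)C(=O)OC)[C@H]1C=C
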